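Two earlier runs, autumn and dusk, stand behind three new flasks.

| flask | starting material | capture agent | temperature | remark | time |
|---|---|---|---|---|---|
| autumn | 1.3 M | 0.60 M | 38 °C | run made earlier |  |
| dusk | 3 M | 0.60 M | 65 °C | run made earlier |  |
| Friday's | 2.0 M | 0.600 M | 50 °C |  | 40 h |
| Thursday's | 2.0 M | 0.600 M | 75 °C |  | 40 h |
| Sunday's | 2.0 M | 0.600 M | 25 °C |  | 40 h |

| run | time / h | target / % | starting material / % |
|---|---|---|---|
| autumn | 5.00 | 1.5 | 19.0 |
| autumn | 10.0 | 12.5 | 4.5 |
| autumn | 15.0 | 27.2 | 0 |
| autumn | 20.0 | 41.4 | 0 |
| autumn | 25.0 | 51.0 | 1.7 |
| dusk | 0.500 | 19.5 | 0.3 |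
| dusk | 1.50 | 76.4 | 0 |
| dusk | 3.00 | 89.2 | 0.1 |
| dusk | 4.00 | 89.5 | 1.2 |
| dusk | 6.00 | 91.3 | 1.2 |

(standard deviation of a reading: 1 percentage point)

- amounts and yields of target count crystals too
- given per volume of solution although it is solid: crystals
- steps that have been proposed: intermediate A + capture agent -> trapped intermediate; starting material -> decomposition product; intermediate B -> intermediate C; starting material -> intermediate A; intermediate A -> intermediate B; intermediate C -> target; crystals <-> target

- which of the two there is more of at the end, Friday's (target / trapped intermediate)
- which of the two there is more of at the end, Thursday's (target / trapped intermediate)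
- which of the two there is more of at the end, Sunday's (target / trapped intermediate)
- final target, as a percentage of the starting material charged, in Friday's
- final target, as a percentage of the starting material charged, in Thursday's
- final target, as a percentage of the starting material charged, in Sunday's

The autumn run passes half of its charge as target at about 24.5 h, and the dusk run at about 1.04 h, both read between neighbouring readings. I assume that percent target follows temperature and not the charge, so this gap of 23.6 times gives an apparent activation energy of 102 kJ/mol.

So I divide a time at Sunday's temperature by 5.62 to get the autumn time worth the same; I call this divisor the clock factor. Sunday's 40 h is then 7.11 h of autumn time, and the autumn readings put target there at about 6.15 %.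

Friday's gets 174 h of autumn time, which is more than the 142 h that the last dusk reading is worth. I therefore expect Friday's and the hotter Thursday's to have stopped by 40 h.

The forecast gives target 81 % on Friday's (73 % to 87 %), 92 % on Thursday's (85 % to 97 %) and 5 % on Sunday's (1 % to 15 %), where “the run is still in its lag”. It puts trapped intermediate ahead on Sunday's and target ahead on the other two. My Sunday's figure stands a little higher.

The flasks give 83.2 % on Friday's, 90.5 % on Thursday's and 4.46 % on Sunday's, with the forecast's leaders and ranges holding.

    intermediate A + capture agent → trapped intermediate (k = 0.0253 /M/h, Ea = 75.0 kJ/mol)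
    starting material → decomposition product (k = 4.70 × 10⁻⁵ /h, Ea = 118 kJ/mol)
    intermediate B → intermediate C (k = 0.0709 /h, Ea = 108 kJ/mol)
    starting material → intermediate A (k = 0.0562 /h, Ea = 105 kJ/mol)
    intermediate A → intermediate B (k = 0.0192 /h, Ea = 107 kJ/mol)
    intermediate C → target (k = 0.0213 /h, Ea = 98.0 kJ/mol)
    crystals ⇌ target, rate k7*(cs7 - [target]) while solid is left; crystals form when [target] > cs7 (solubility = 34.0 mM, k = 0.628 /h)
    (constants at 25 °C)

Sunday's holds 16.4 % trapped intermediate against 4.46 % target at 40 h, yet left until 400 h it holds 73.9 % target. Put to use once more, the clock factor makes Sunday's 20.0 h into 3.56 h of autumn time, before the first autumn reading of 1.5 %, and Sunday's then holds less, at 0.536 %.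

Sunday's flask read at 3.0 d is 12.8 h of autumn time, and the autumn readings put target there at about 20.7 %. The flask holds 18.3 %.

The readings stem from a simulated flask with constants of no real substance; the scatter is artificial.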